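**Retrosynthetic overview**
1. Last bond C2''–C3'': Heck coupling of the ring vinyl group with the (2E,4E)-5-bromopentadienamide of 2-amino-3-hydroxycyclopentenone (made from glutaconaldehyde potassium salt and cyclopentane-1,3-dione).
2. Enamide C–N: copper-catalysed amidation of a 2-iodo epoxyquinol with (2E,4E,6R)-4,6-dimethyldeca-2,4-dienamide (stereocentre bought in (S)-3-bromo-2-methylpropan-1-ol).
3. Epoxyquinol from an anti-bis-epoxide: the distal oxirane becomes allylic alcohol then enone; the proximal oxirane (the target's) comes from hydroxyl-directed epoxidation.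
4. Key step: the tertiary C–O bond (target C4) forms in a [2,3]-sigmatropic rearrangement of an allylic selenoxide, which carries the C3 configuration of (−)-shikimic acid to C1; the ester carbon becomes the first chain carbon.
5. Ring order: carbocycle bought (shikimic acid), then the first oxirane from the 4,5-diol, then the second oxirane (kept), then the first oxirane is opened; the cyclopentenone ring is bought.

Assumption: the SMILES is taken as drawn, i.e. (1S,5S,6R) epoxyquinol with the tertiary hydroxyl syn to the oxirane, a (6R) side chain and the aminocyclopentenone as its enol; shikimate-derived intermediates are discussed with ring atoms C1–C6 (C1 carries the ester carbon).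

**Steps**

Step 1
Reactants: 1 (−)-shikimic acid
Product: 2 methyl (3R,4S,5R)-3,4,5-trihydroxycyclohex-1-ene-1-carboxylate
Conditions: MeOH, H2SO4 (cat.), reflux
Reagents that add atoms: methanol, CO
Why: Fischer esterification, which leaves the three bought stereocentres untouched.

Step 2
Reactants: 2 methyl (3R,4S,5R)-3,4,5-trihydroxycyclohex-1-ene-1-carboxylate
Product: 3 methyl (1S,5R,6R)-5-hydroxy-7-oxabicyclo[4.1.0]hept-3-ene-3-carboxylate
Conditions: PPh3, DIAD, THF, 0 °C → rt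
Reagents that add atoms: none
Why: Intramolecular Mitsunobu reaction in which the unhindered C5 hydroxyl is activated and displaced by the trans C4 oxygen with inversion at C5, giving the oxirane cis to the untouched allylic C3 hydroxyl (a reported one-step conversion of methyl shikimate).

Step 3
Reactants: 3 methyl (1S,5R,6R)-5-hydroxy-7-oxabicyclo[4.1.0]hept-3-ene-3-carboxylate
Product: 4 methyl (1S,5S,6S)-5-(phenylselanyl)-7-oxabicyclo[4.1.0]hept-3-ene-3-carboxylate
Conditions: N-(phenylseleno)phthalimide, PBu3, THF, −20 °C → rt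
Reagents that add atoms: N-(phenylseleno)phthalimide, O=C1c2ccccc2C(=O)N1[Se]c1ccccc1
Why: Grieco–Nicolaou selenenylation (Mitsunobu-type), in which PhSe− displaces the C3 alkoxyphosphonium by SN2 with inversion so that selenium ends on the ring face opposite to the oxirane.

Step 4
Reactants: 4 methyl (1S,5S,6S)-5-(phenylselanyl)-7-oxabicyclo[4.1.0]hept-3-ene-3-carboxylate
Product: 7 methyl (1S,3S,6R)-3-hydroxy-7-oxabicyclo[4.1.0]hept-4-ene-3-carboxylate, via allylic selenoxide 5 (not isolated), via selenenate ester 6 (not isolated)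
Conditions: 30% H2O2, pyridine, CH2Cl2, −20 °C → rt
Reagents that add atoms: hydrogen peroxide, OO
Why: [2,3]-Sigmatropic rearrangement of the allylic selenoxide (Sharpless–Reich) followed by Se–O cleavage, in which oxygen is delivered suprafacially to C1 on the face that carried selenium, so the bought C3 centre fixes the new tertiary carbinol (C4 of the target) while the alkene moves to C2=C3.

Step 5
Reactants: 7 methyl (1S,3S,6R)-3-hydroxy-7-oxabicyclo[4.1.0]hept-4-ene-3-carboxylate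
Product: 8 methyl (1S,2R,4R,5S,7S)-5-hydroxy-3,8-dioxatricyclo[5.1.0.0(2,4)]octane-5-carboxylate
Conditions: VO(acac)2 (5 mol %), tBuOOH, CH2Cl2, 0 °C → rt
Reagents that add atoms: tert-butyl hydroperoxide, CC(C)(C)OO
Why: Vanadium-catalysed hydroxyl-directed epoxidation, in which the tertiary allylic hydroxyl delivers oxygen syn to itself on the face that is also anti to the first oxirane, setting both epoxide carbons of the target syn to the carbinol.

Step 6
Reactants: 8 methyl (1S,2R,4R,5S,7S)-5-hydroxy-3,8-dioxatricyclo[5.1.0.0(2,4)]octane-5-carboxylate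
Product: 10 (1S,2R,4R,5R,7S)-5-ethenyl-3,8-dioxatricyclo[5.1.0.0(2,4)]octan-5-ol, via hydroxy aldehyde 9 (not isolated)
Conditions: iBu2AlH (2.2 equiv), CH2Cl2, −78 °C; then Ph3PCH3Br/KN(SiMe3)2 (3 equiv), THF, −78 °C → rt
Reagents that add atoms: methyltriphenylphosphonium bromide, C[P+](c1ccccc1)(c1ccccc1)c1ccccc1.[Br-]
Why: One-pot iBu2AlH half-reduction and Wittig methylenation, in which the chelated aluminium hemiacetal of the α-hydroxy ester releases the aldehyde only as the ylide consumes it, so no stereocentre is touched and the ester carbon becomes C1''.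

Step 7
Reactants: 10 (1S,2R,4R,5R,7S)-5-ethenyl-3,8-dioxatricyclo[5.1.0.0(2,4)]octan-5-ol
Product: 13 (1R,2S,5S,6R)-2-ethenyl-7-oxabicyclo[4.1.0]hept-3-ene-2,5-diol, via hydroxy selenide 11 (not isolated), via hydroxy selenoxide 12 (not isolated)
Conditions: (PhSe)2, NaBH4, EtOH, rt → 50 °C; then 30% H2O2, THF, 0 °C → rt
Reagents that add atoms: none
Why: Sharpless–Lauer epoxide-to-allylic-alcohol conversion, in which selenolate opens the distal oxirane trans-diaxially at its only unhindered carbon (next to CH2) and the selenoxide undergoes syn-elimination away from the new carbinol, whose configuration is irrelevant because it is oxidised next.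

Step 8
Reactants: 13 (1R,2S,5S,6R)-2-ethenyl-7-oxabicyclo[4.1.0]hept-3-ene-2,5-diol
Product: 14 (1S,5S,6R)-5-ethenyl-5-hydroxy-7-oxabicyclo[4.1.0]hept-3-en-2-one
Conditions: MnO2, CH2Cl2, rt
Reagents that add atoms: none
Why: Allylic oxidation with MnO2 is selective for the secondary allylic alcohol and leaves the tertiary alcohol, the oxirane and the vinyl group untouched.

Step 9
Reactants: 14 (1S,5S,6R)-5-ethenyl-5-hydroxy-7-oxabicyclo[4.1.0]hept-3-en-2-one
Product: 15 (1S,5S,6R)-5-ethenyl-5-hydroxy-3-iodo-7-oxabicyclo[4.1.0]hept-3-en-2-one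
Conditions: I2, pyridine, CH2Cl2, 0 °C → rt
Reagents that add atoms: iodine, [I][I]
Why: Johnson α-iodination of the enone (conjugate addition of pyridine, iodination of the enolate, elimination), well precedented on 4-hydroxy-5,6-epoxycyclohexenones.

Step 10
Reactants: 16 (S)-3-bromo-2-methylpropan-1-ol
Product: 17 (R)-2-methylhexan-1-ol
Conditions: nPrMgBr (3 equiv), Li2CuCl4 (5 mol %), THF, −78 °C → 0 °C
Reagents that add atoms: n-propylmagnesium bromide, CCC[Mg]Br
Why: Copper-catalysed Kochi–Schlosser sp3–sp3 coupling of the Grignard reagent with the primary bromide of the magnesium alkoxide, in which the bought stereocentre is not a reacting centre (S becomes R only through the priority change).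

Step 11
Reactants: 17 (R)-2-methylhexan-1-ol
Product: 19 (2E,4R)-2,4-dimethyloct-2-enal, via aldehyde 18 (not isolated)
Conditions: PhI(OAc)2, TEMPO (10 mol %), CH2Cl2, rt; then Ph3P=C(CH3)CHO, rt → 40 °C
Reagents that add atoms: 2-(triphenylphosphoranylidene)propanal, CC(C=O)=P(c1ccccc1)(c1ccccc1)c1ccccc1
Why: One-pot TEMPO oxidation and Wittig olefination, in which the epimerisable α-branched aldehyde is trapped as it forms by the stabilised ylide, which gives the (E)-trisubstituted enal as usual for stabilised ylides.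

Step 12
Reactants: 19 (2E,4R)-2,4-dimethyloct-2-enal
Product: 20 (2E,4E,6R)-4,6-dimethyldeca-2,4-dienamide
Conditions: (EtO)2P(O)CH2CONH2, NaH, THF, 0 °C → rt
Reagents that add atoms: diethyl (2-amino-2-oxoethyl)phosphonate, CCOP(=O)(CC(N)=O)OCC
Why: Horner–Wadsworth–Emmons olefination with the carbamoyl-stabilised phosphonate gives the (E)-acrylamide directly and completes the (2E,4E)-dienamide.

Step 13
Reactants: 15 (1S,5S,6R)-5-ethenyl-5-hydroxy-3-iodo-7-oxabicyclo[4.1.0]hept-3-en-2-one; 20 (2E,4E,6R)-4,6-dimethyldeca-2,4-dienamide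
Product: 21 (2E,4E,6R)-N-[(1S,5S,6R)-5-ethenyl-5-hydroxy-2-oxo-7-oxabicyclo[4.1.0]hept-3-en-3-yl]-4,6-dimethyldeca-2,4-dienamide
Conditions: CuI (10 mol %), N,N'-dimethylethylenediamine (20 mol %), Cs2CO3, THF, 50 °C
Reagents that add atoms: none
Why: Goldberg–Buchwald copper-catalysed vinylic amidation of the activated α-iodoenone with the primary amide forms the enamide C–N bond with retention of the ring alkene and without touching the stereocentres.

Step 14
Reactants: 22 cyclopentane-1,3-dione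
Product: 23 2-(hydroxyimino)cyclopentane-1,3-dione
Conditions: NaNO2, aq. HCl, 0 °C
Reagents that add atoms: sodium nitrite, [Na+].[O-]N=O
Why: Nitrosation of the doubly activated methylene gives the 2-oxime.

Step 15
Reactants: 23 2-(hydroxyimino)cyclopentane-1,3-dione
Product: 24 2-amino-3-hydroxycyclopent-2-en-1-one hydrochloride
Conditions: H2 (1 atm), Pd on carbon (Pd/C), HCl, MeOH, rt
Reagents that add atoms: hydrogen chloride, Cl
Why: Catalytic hydrogenation of the oxime to the primary amine, isolated as the hydrochloride of the enolised aminodione to prevent self-condensation.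

Step 16
Reactants: 25 potassium (1E,3E)-5-oxopenta-1,3-dien-1-olate (glutaconaldehyde potassium salt)
Product: 26 (2E,4E)-5-bromopenta-2,4-dienal
Conditions: PPh3, Br2, CH2Cl2, 0 °C → rt
Reagents that add atoms: bromine, BrBr
Why: Deoxybromination of the vinylogous formate anion by Ph3PBr2 (addition–elimination, Becher's method), which gives the thermodynamically favoured (2E,4E)-bromodienal.

Step 17
Reactants: 26 (2E,4E)-5-bromopenta-2,4-dienal
Product: 27 (2E,4E)-5-bromopenta-2,4-dienoic acid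
Conditions: NaClO2, NaH2PO4, 2-methylbut-2-ene, tBuOH/H2O, rt
Reagents that add atoms: sodium chlorite, [Na+].[O-]Cl=O
Why: Pinnick oxidation converts the enal to the acid without touching the bromodiene.

Step 18
Reactants: 27 (2E,4E)-5-bromopenta-2,4-dienoic acid; 24 2-amino-3-hydroxycyclopent-2-en-1-one hydrochloride
Product: 29 (2E,4E)-5-bromo-N-(2-hydroxy-5-oxocyclopent-1-en-1-yl)penta-2,4-dienamide, via acid chloride 28 (not isolated)
Conditions: (COCl)2, DMF (cat.), CH2Cl2, 0 °C; then 24, Et3N, CH2Cl2, 0 °C → rt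
Reagents that add atoms: none
Why: N-Acylation of the amine by the acid chloride made in situ, any O-acylated enol passing its acyl group on to nitrogen.

Step 19
Reactants: 21 (2E,4E,6R)-N-[(1S,5S,6R)-5-ethenyl-5-hydroxy-2-oxo-7-oxabicyclo[4.1.0]hept-3-en-3-yl]-4,6-dimethyldeca-2,4-dienamide; 29 (2E,4E)-5-bromo-N-(2-hydroxy-5-oxocyclopent-1-en-1-yl)penta-2,4-dienamide
Product: 30 (2E,4E,6R)-N-[(1S,5S,6R)-5-hydroxy-5-[(1E,3E,5E)-7-[(2-hydroxy-5-oxocyclopent-1-en-1-yl)amino]-7-oxohepta-1,3,5-trien-1-yl]-2-oxo-7-oxabicyclo[4.1.0]hept-3-en-3-yl]-4,6-dimethyldeca-2,4-dienamide (CNP0262080.2)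
Conditions: Pd(OAc)2 (10 mol %), nBu4NCl, NaHCO3, DMF, 40 °C, dark
Reagents that add atoms: none
Why: Mizoroki–Heck coupling under Jeffery conditions, in which oxidative addition of the vinyl bromide with retention, insertion into the only monosubstituted alkene and syn β-hydride elimination away from the quaternary carbinol give the (1E,3E,5E)-triene without involving any stereocentre.

**Compound list**
1 | (−)-shikimic acid, (3R,4S,5R)-3,4,5-trihydroxycyclohex-1-ene-1-carboxylic acid | OC(=O)C1=C[C@@H](O)[C@@H](O)[C@H](O)C1 | starting material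
2 | methyl (3R,4S,5R)-3,4,5-trihydroxycyclohex-1-ene-1-carboxylate | COC(=O)C1=C[C@@H](O)[C@@H](O)[C@H](O)C1 | intermediate
3 | methyl (1S,5R,6R)-5-hydroxy-7-oxabicyclo[4.1.0]hept-3-ene-3-carboxylate (oxirane cis to the hydroxyl) | COC(=O)C1=C[C@@H](O)[C@H]2O[C@H]2C1 | intermediate
4 | methyl (1S,5S,6S)-5-(phenylselanyl)-7-oxabicyclo[4.1.0]hept-3-ene-3-carboxylate (selenium trans to the oxirane) | COC(=O)C1=C[C@H]([Se]c2ccccc2)[C@H]3O[C@H]3C1 | intermediate
5 | methyl (1S,5S,6S)-5-(benzeneseleninyl)-7-oxabicyclo[4.1.0]hept-3-ene-3-carboxylate (selenium configuration undefined) | COC(=O)C1=C[C@H]([Se](=O)c2ccccc2)[C@H]3O[C@H]3C1 | intermediate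
6 | methyl (1S,3S,6R)-3-[(phenylselanyl)oxy]-7-oxabicyclo[4.1.0]hept-4-ene-3-carboxylate | COC(=O)[C@@]1(O[Se]c2ccccc2)C=C[C@H]3O[C@H]3C1 | intermediate
7 | methyl (1S,3S,6R)-3-hydroxy-7-oxabicyclo[4.1.0]hept-4-ene-3-carboxylate (hydroxyl trans to the oxirane) | COC(=O)[C@@]1(O)C=C[C@H]2O[C@H]2C1 | intermediate
8 | methyl (1S,2R,4R,5S,7S)-5-hydroxy-3,8-dioxatricyclo[5.1.0.0(2,4)]octane-5-carboxylate (anti-bis-epoxide, hydroxyl syn to the neighbouring oxirane) | COC(=O)[C@@]1(O)[C@@H]2O[C@@H]2[C@H]3O[C@H]3C1 | intermediate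
9 | (1S,2R,4R,5S,7S)-5-hydroxy-3,8-dioxatricyclo[5.1.0.0(2,4)]octane-5-carbaldehyde | O=C[C@@]1(O)[C@@H]2O[C@@H]2[C@H]3O[C@H]3C1 | intermediate
10 | (1S,2R,4R,5R,7S)-5-ethenyl-3,8-dioxatricyclo[5.1.0.0(2,4)]octan-5-ol | C=C[C@@]1(O)[C@@H]2O[C@@H]2[C@H]3O[C@H]3C1 | intermediate
11 | (1R,2R,4R,5R,6R)-2-ethenyl-4-(phenylselanyl)-7-oxabicyclo[4.1.0]heptane-2,5-diol | C=C[C@@]1(O)[C@@H]2O[C@@H]2[C@@H](O)[C@H]([Se]c3ccccc3)C1 | intermediate
12 | (1R,2R,4R,5R,6R)-4-(benzeneseleninyl)-2-ethenyl-7-oxabicyclo[4.1.0]heptane-2,5-diol (selenium configuration undefined) | C=C[C@@]1(O)[C@@H]2O[C@@H]2[C@@H](O)[C@H]([Se](=O)c3ccccc3)C1 | intermediate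
13 | (1R,2S,5S,6R)-2-ethenyl-7-oxabicyclo[4.1.0]hept-3-ene-2,5-diol | C=C[C@@]1(O)[C@@H]2O[C@@H]2[C@@H](O)C=C1 | intermediate
14 | (1S,5S,6R)-5-ethenyl-5-hydroxy-7-oxabicyclo[4.1.0]hept-3-en-2-one | C=C[C@@]1(O)[C@@H]2O[C@@H]2C(=O)C=C1 | intermediate
15 | (1S,5S,6R)-5-ethenyl-5-hydroxy-3-iodo-7-oxabicyclo[4.1.0]hept-3-en-2-one | C=C[C@@]1(O)[C@@H]2O[C@@H]2C(=O)C(I)=C1 | intermediate
16 | (S)-3-bromo-2-methylpropan-1-ol | BrC[C@@H](C)CO | starting material
17 | (R)-2-methylhexan-1-ol | CCCC[C@@H](C)CO | intermediate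
18 | (R)-2-methylhexanal | CCCC[C@@H](C)C=O | intermediate
19 | (2E,4R)-2,4-dimethyloct-2-enal | CCCC[C@@H](C)/C=C(C)/C=O | intermediate
20 | (2E,4E,6R)-4,6-dimethyldeca-2,4-dienamide | CCCC[C@@H](C)/C=C(C)/C=C/C(N)=O | intermediate
21 | (2E,4E,6R)-N-[(1S,5S,6R)-5-ethenyl-5-hydroxy-2-oxo-7-oxabicyclo[4.1.0]hept-3-en-3-yl]-4,6-dimethyldeca-2,4-dienamide | CCCC[C@@H](C)/C=C(C)/C=C/C(=O)NC1=C[C@@](O)(C=C)[C@@H]2O[C@@H]2C1=O | intermediate
22 | cyclopentane-1,3-dione | O=C1CCC(=O)C1 | starting material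
23 | 2-(hydroxyimino)cyclopentane-1,3-dione | ON=C1C(=O)CCC1=O | intermediate
24 | 2-amino-3-hydroxycyclopent-2-en-1-one hydrochloride | Cl.NC1=C(O)CCC1=O | intermediate
25 | potassium (1E,3E)-5-oxopenta-1,3-dien-1-olate (glutaconaldehyde potassium salt) | [K+].[O-]/C=C/C=C/C=O | starting material
26 | (2E,4E)-5-bromopenta-2,4-dienal | Br/C=C/C=C/C=O | intermediate
27 | (2E,4E)-5-bromopenta-2,4-dienoic acid | Br/C=C/C=C/C(O)=O | intermediate
28 | (2E,4E)-5-bromopenta-2,4-dienoyl chloride | Br/C=C/C=C/C(Cl)=O | intermediate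
29 | (2E,4E)-5-bromo-N-(2-hydroxy-5-oxocyclopent-1-en-1-yl)penta-2,4-dienamide | Br/C=C/C=C/C(=O)NC1=C(O)CCC1=O | intermediate
30 | (2E,4E,6R)-N-[(1S,5S,6R)-5-hydroxy-5-[(1E,3E,5E)-7-[(2-hydroxy-5-oxocyclopent-1-en-1-yl)amino]-7-oxohepta-1,3,5-trien-1-yl]-2-oxo-7-oxabicyclo[4.1.0]hept-3-en-3-yl]-4,6-dimethyldeca-2,4-dienamide | CCCC[C@@H](C)/C=C(C)/C=C/C(=O)NC1=C[C@@](O)(/C=C/C=C/C=C/C(=O)NC2=C(O)CCC2=O)[C@@H]2O[C@@H]2C1=O | target

**Step count and risks**
Total steps: 19. Longest linear sequence: 11 steps (1–9, 13, 19) from shikimic acid.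

Most likely to fail:

Step 7. Two oxiranes compete for the selenolate, and the alkoxide formed can migrate into the remaining oxirane (Payne). The fallback is a non-basic halohydrin route that sets out from 10. Li2NiBr4 in THF at 0 °C opens the distal oxirane to the bromohydrin (1R,2R,4R,5R,6R)-4-bromo-2-ethenyl-7-oxabicyclo[4.1.0]heptane-2,5-diol F1. Dess–Martin periodinane oxidises it to the bromo ketone (1S,3R,5R,6R)-3-bromo-5-ethenyl-5-hydroxy-7-oxabicyclo[4.1.0]heptan-2-one F2. Li2CO3/LiBr in DMF then eliminates HBr, and the route is rejoined at enone 14.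

Step 13. The iodo epoxyquinol is base-sensitive and the conjugated amide is a modest nucleophile. The fallback brings nitrogen in as azide and finishes the acyl chain by olefination; it sets out from 10. NaN3/NH4Cl in aqueous MeOH opens the distal oxirane to the azido alcohol (1R,2R,4R,5S,6R)-4-azido-2-ethenyl-7-oxabicyclo[4.1.0]heptane-2,5-diol F3. Dess–Martin periodinane gives the azido ketone (1S,3R,5R,6R)-3-azido-5-ethenyl-5-hydroxy-7-oxabicyclo[4.1.0]heptan-2-one F4. Et3N triggers loss of N2 and tautomerisation to the amino enone (1S,5S,6R)-3-amino-5-ethenyl-5-hydroxy-7-oxabicyclo[4.1.0]hept-3-en-2-one F5. Diethylphosphonoacetyl chloride with pyridine gives the phosphonoacetamide diethyl [2-({(1S,5S,6R)-5-ethenyl-5-hydroxy-2-oxo-7-oxabicyclo[4.1.0]hept-3-en-3-yl}amino)-2-oxoethyl]phosphonate F6. Its Horner–Wadsworth–Emmons reaction with enal 19 (LiCl, DBU, MeCN) comes back to the route at 21.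

Step 19. The Heck coupling is run on a base- and light-sensitive polyene with an acidic coupling partner. The fallback is a boron-based cross-coupling that sets out from 21. Cross-metathesis with 4,4,5,5-tetramethyl-2-vinyl-1,3,2-dioxaborolane (second-generation Grubbs catalyst, CH2Cl2, 40 °C) gives the alkenylboronate (2E,4E,6R)-N-[(1S,5S,6R)-5-hydroxy-2-oxo-5-[(E)-2-(4,4,5,5-tetramethyl-1,3,2-dioxaborolan-2-yl)ethenyl]-7-oxabicyclo[4.1.0]hept-3-en-3-yl]-4,6-dimethyldeca-2,4-dienamide F7. Suzuki–Miyaura coupling of F7 with 29 (Pd(PPh3)4, aqueous K3PO4, THF, rt) comes back at the target 30.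

Further compounds
F1 | step 7 | (1R,2R,4R,5R,6R)-4-bromo-2-ethenyl-7-oxabicyclo[4.1.0]heptane-2,5-diol | C=C[C@@]1(O)[C@@H]2O[C@@H]2[C@@H](O)[C@H](Br)C1
F2 | step 7 | (1S,3R,5R,6R)-3-bromo-5-ethenyl-5-hydroxy-7-oxabicyclo[4.1.0]heptan-2-one | C=C[C@@]1(O)[C@@H]2O[C@@H]2C(=O)[C@H](Br)C1
F3 | step 13 | (1R,2R,4R,5S,6R)-4-azido-2-ethenyl-7-oxabicyclo[4.1.0]heptane-2,5-diol | C=C[C@@]1(O)[C@@H]2O[C@@H]2[C@@H](O)[C@H](N=[N+]=[N-])C1
F4 | step 13 | (1S,3R,5R,6R)-3-azido-5-ethenyl-5-hydroxy-7-oxabicyclo[4.1.0]heptan-2-one | C=C[C@@]1(O)[C@@H]2O[C@@H]2C(=O)[C@H](N=[N+]=[N-])C1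
F5 | step 13 | (1S,5S,6R)-3-amino-5-ethenyl-5-hydroxy-7-oxabicyclo[4.1.0]hept-3-en-2-one | C=C[C@@]1(O)[C@@H]2O[C@@H]2C(=O)C(N)=C1
F6 | step 13 | diethyl [2-({(1S,5S,6R)-5-ethenyl-5-hydroxy-2-oxo-7-oxabicyclo[4.1.0]hept-3-en-3-yl}amino)-2-oxoethyl]phosphonate | CCOP(=O)(CC(=O)NC1=C[C@@](O)(C=C)[C@@H]2O[C@@H]2C1=O)OCC
F7 | step 19 | (2E,4E,6R)-N-[(1S,5S,6R)-5-hydroxy-2-oxo-5-[(E)-2-(4,4,5,5-tetramethyl-1,3,2-dioxaborolan-2-yl)ethenyl]-7-oxabicyclo[4.1.0]hept-3-en-3-yl]-4,6-dimethyldeca-2,4-dienamide | CCCC[C@@H](C)/C=C(C)/C=C/C(=O)NC1=C[C@@](O)(/C=C/B2OC(C)(C)C(C)(C)O2)[C@@H]3O[C@@H]3C1=O
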